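(The runs were computed from invented constants, and the scatter is random.)

1. The summer run leads the spring run early, 43.2% against 27.0% at 2.00 min, yet at 30.0 min it stands at 79.1% against 79.6%: the hotter run gains pace but no target.

| flask | substrate | partner | temperature | remark | time |
|---|---|---|---|---|---|
| spring | 0.20 M | 0.40 M | 100 °C | the very flask that is asked about, followed so far |  |
| summer | 0.20 M | 0.40 M | 106 °C | run made earlier |  |
| flask | 0.20 M | 0.400 M | 100 °C |  | 40 min |

- spring (time / min: target / %): 2.00: 27.0; 6.00: 71.1; 12.0: 80.9; 20.0: 80.8; 25.0: 78.6; 30.0: 79.6
- summer (time / min: target / %): 2.00: 43.2; 6.00: 76.5; 12.0: 78.1; 20.0: 78.6; 25.0: 78.9; 30.0: 79.1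

(scatter of a reading: 1 percentage point)

2. From 12.0 min to 30.0 min the spring run averages 80.0% and the summer run 78.7%. So the spring run keeps a gap of 20.0%, the gap being the share of charged substrate that stands outside target at the plateau. The summer run keeps 21.3%. The two gaps differ by 1.3 percentage points against a scatter of 1 point per reading, so these readings do not clearly part the two plateaus.

3. Further target in the asked flask, which is the spring run continued, has to come out of this gap. Homo product and side product form by one-way steps, but substrate <-> dormant form runs both ways, so the gap may hold a store (a resting state). A flat line does not rule that out: the summer run climbs 1 point from 12.0 min to 30.0 min, which is within the scatter, so these readings do not show whether a slow release runs.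

- target, in percent of the substrate first charged, at 40 min
- the option that brings most further target ("none" if no option brings more than 2 percentage points) (blue / red / violet / ochre / none)
- target present, with what was taken out counted in, in percent of the substrate first charged, after blue
- target present, with what was taken out counted in, in percent of the substrate first charged, after red

- blue: at 40 min take out 90% of the target then present, then wait 80 min
- red: change nothing and wait 80 min more
- violet: at 40 min raise the temperature by 20 K, then wait 80 min
- ochre: at 40 min add partner, 100% of the amount charged, then wait 80 min

- percentages count the substrate that a species holds: one homo product or side product counts as two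
- target taken out counts as made
- steps thought possible: substrate + open intermediate -> side product; 2 open intermediate -> homo product; substrate <-> open intermediate; substrate <-> dormant form; partner -> second intermediate; open intermediate + second intermediate -> target
- additions bring no volume worth counting

My reckoning gives 80.0% for now, and I commit to violet, the option that heats a possibly slow release.

4. The forecast gives 80% (range 78.9% to 81%), 80.4% after blue, 80.4% after red, and best: none. On the dormant form it says: “Any dormant reserve must be small or very slow to release, since the hotter run ends no higher.” We part on the best option.

5. substrate + open intermediate → side product (k = 0.00806 /M/s, Ea = 79.0 kJ/mol); 2 open intermediate → homo product (k = 0.0151 /M/s, Ea = 75.0 kJ/mol); substrate ⇌ open intermediate (K = 0.260, k = 0.0259 /s, Ea = 101 kJ/mol, ΔH = −23.0 kJ/mol); substrate ⇌ dormant form (K = 28.0, k = 9.29 × 10⁻⁴ /s, Ea = 114 kJ/mol, ΔH = −16.0 kJ/mol); partner → second intermediate (k = 0.00222 /s, Ea = 103 kJ/mol); open intermediate + second intermediate → target (k = 0.693 /M/s, Ea = 58.0 kJ/mol); (constants at 100 °C)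

The asked flask holds 80.4% at 40 min, and the best option is violet, which brings 8.9 points against 1.8 points for red. Blue ends at 82.2% and red at 82.2%, with target taken out counted in. At 40.0 min the dormant form in this flask stands at 12.8%, which is 64.0% of the gap. The neighbour flask with 0.34 M of substrate ends at 70.9%, a gap of 29.1%, wider by 9.1 points, and at 40.0 min its dormant form holds 15.4%.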